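Birch lost free monomer along a straight line in the logarithm, and so did larch, which held more transfer agent.

| flask | free monomer | transfer agent | initiator | impurity | remark | time |
|---|---|---|---|---|---|---|
| birch | 0.30 M | 1.5 mM | 15 mM | 19 mM | run made earlier |  |
| larch | 0.30 M | 2.2 mM | 15 mM | 19 mM | run made earlier |  |
| flask | 0.30 M | 3.00 mM | 15 mM | 19 mM |  | 8.0 min |

| run | time / min | monomer in chains / % | free monomer / % |
|---|---|---|---|
| birch | 1.33 | 7.5 | 87.5 |
| birch | 2.50 | 13.0 | 77.0 |
| birch | 4.00 | 19.3 | 66.5 |
| birch | 5.00 | 21.6 | 60.2 |
| larch | 0.667 | 4.2 | 93.3 |
| larch | 1.50 | 8.1 | 84.7 |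
| larch | 3.00 | 15.0 | 73.2 |
| larch | 5.00 | 21.8 | 61.2 |

(standard deviation of a reading: 0.5 percentage points)

* average number of monomer units in a chain (chains begun, living or dead) at 8.0 min
* part of the free monomer that has reacted at 8.0 min

- the average divides the monomer in chains by the number of chains begun, living and dead together
- the earlier runs do not show the number of chains; that part of a forecast is a guess

*What is the time constant of the loss?* Let M be free monomer as a fraction of its charge. Then M = exp(−kt), with k a pseudo-first-order constant, and the last readings of the two runs average k = 0.0999 min⁻¹.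

*Does the reacted monomer reach chains?* Part of it does in birch: its last reading leaves a gap G, monomer found neither free nor in chains, of 18.2% of the charge.

*A stock taken once, or a leak?* In birch, G is 40.0% of the reacted monomer at the first reading and 45.7% at the last, so I read it as a leak in parallel, dG/dt = k_b M. Here k_b, the leak constant, is the part of k that feeds the gap. Integrating gives G = (k_b/k)c, with c the reacted part. The two runs read k_b = 0.0447 min⁻¹.

*And at 8.0 min?* My reckoning for the flask gives c = 55.0% and a gap G of 24.6%, both as parts of the charge.

*And dp?* The runs do not show chains begun, so I commit to no number.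

The forecast says c = 55.8% and dp = 5.4, adding: “The number of chains is a guess.”

The flask gives c = 53.0% and dp = 30.1.

    free monomer + initiator → living end + monomer in chains (k = 0.0780 M⁻¹ s⁻¹)
    free monomer + living end → monomer in chains + living end, rate k2*[living end]*[free monomer] (k = 0.370 M⁻¹ s⁻¹)
    living end + transfer agent → dead chain (kL = 0.400 M⁻¹ s⁻¹)
    initiator + impurity → spent initiator (k = 8.60 M⁻¹ s⁻¹)
    free monomer → uncatalysed product (k = 7.60 × 10⁻⁴ s⁻¹)

In the flask, the half-life of free monomer by the step into chains, 14 min at 2.96 min, stands close to its half-life by the step into uncatalysed product, 15 min at 8.00 min, and at 8.00 min the flask holds 27.7% monomer in chains and 25.2% uncatalysed product. Taking k from what is left, k_b gives a gap G of 25.1% for this flask, and for a neighbour flask charged with 0.0047 M impurity, with 16.1% free monomer left, it gives 16.4% against the 17.1% uncatalysed product that neighbour holds.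

All runs come from a simulation on assumed constants; noise was put on by code.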